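**Retrosynthetic overview** (elemane numbering: ring C5–C10; C4(=C3)–C15 on C5; C14 methyl and C1=C2 vinyl on C10; C11(=C13)–C12 on C7)
1. The feature used: on ring C5–C10, the C8 acyloxy group and the C7 acrylic acid unit C11(=C13)–C12O2H are cis, so C7–C8 with these groups is a ring-opened cis-fused α-methylene-γ-butyrolactone (ring O8–C8–C7–C11–C12).
2. Key disconnection C7–C8: indium Barbier closure of the acyclic (Z)-2-(bromomethyl)enoate aldehyde 25 forms the carbocycle first and the lactone second (27).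
3. 25 comes from a cyclohexene template that sets C10 (Diels–Alder), C5 (CBS reduction, Eschenmoser–Claisen) and C6 (iodolactonization). The template is opened at C7=C8 by hydroxyl-directed epoxidation and periodic acid, because ozone would not spare the vinyl and methylene groups.
4. The two aldehydes are told apart by selective acetalization of C8; Baylis–Hillman reaction at C7 and bromide transposition follow. O15 carries TBDPS (not TBS) to survive the two mild-acid steps.
5. End game: lactone opening to a PMB ester, C8 acylation with (Z)-4-acetoxy-2-methylbut-2-enoic acid (from 3-methylfuran-2(5H)-one), acid then fluoride deprotection. Ring order: template ring (step 2), opened (step 14), carbocycle then lactone (step 19), lactone opened (step 20).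

Key step: step 19

Assumption: the facial sense of the Diels–Alder catalyst in step 2 is taken from the formyl C–H···O binding model for α-substituted acroleins; if the (S)-catalyst gives the mirror-image aldehyde, the (R)-catalyst is used and nothing else changes.

Step 1
Reactants: 1 methyl vinyl ketone
Product: 2 2-(triisopropylsilyloxy)buta-1,3-diene
Conditions: i-Pr3SiOTf, Et3N, Et2O, 0 °C to rt
Reagents that add atoms: triisopropylsilyl triflate, CC(C)[Si](C(C)C)(C(C)C)OS(=O)(=O)C(F)(F)F
Why: Soft enolization and O-silylation of the enone gives the cross-conjugated silyl dienol ether, a standard preparation of 2-silyloxy dienes.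

Step 2
Reactants: 2 2-(triisopropylsilyloxy)buta-1,3-diene; 3 methacrolein
Product: 4 (S)-1-methyl-4-(triisopropylsilyloxy)cyclohex-3-ene-1-carbaldehyde
Conditions: (S)-3,3-diphenyl-1-(2-methylphenyl)tetrahydro-1H,3H-pyrrolo[1,2-c][1,3,2]oxazaborole·HN(SO2CF3)2 (10 mol%), CH2Cl2, −78 °C
Reagents that add atoms: none
Why: Enantioselective Diels–Alder reaction under chiral oxazaborolidinium (Corey-type) catalysis; the 2-silyloxy diene adds with para regiochemistry and the catalyst-bound s-trans enal is attacked on one face, which sets the quaternary centre C10.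

Step 3
Reactants: 4 (S)-1-methyl-4-(triisopropylsilyloxy)cyclohex-3-ene-1-carbaldehyde
Product: 5 triisopropyl{[(4S)-4-methyl-4-vinylcyclohex-1-en-1-yl]oxy}silane
Conditions: Ph3PCH3Br, KN(SiMe3)2, THF, −78 to 0 °C
Reagents that add atoms: methyltriphenylphosphonium bromide, C[P+](c1ccccc1)(c1ccccc1)c1ccccc1.[Br-]
Why: Wittig methylenation of a non-enolizable aldehyde gives the C1=C2 vinyl group; the silyl enol ether is inert to the ylide and C10 is untouched.

Step 4
Reactants: 5 triisopropyl{[(4S)-4-methyl-4-vinylcyclohex-1-en-1-yl]oxy}silane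
Product: 6 (R)-4-methyl-4-vinylcyclohex-2-en-1-one
Conditions: Pd(OAc)2 (1.1 equiv), DMSO, 50 °C
Reagents that add atoms: none
Why: Saegusa–Ito oxidation dehydrogenates exactly where the enol ether double bond sits, so the C10 configuration passes into the enone without going through the achiral saturated ketone.

Step 5
Reactants: 6 (R)-4-methyl-4-vinylcyclohex-2-en-1-one
Product: 7 (1S,4R)-4-methyl-4-vinylcyclohex-2-en-1-ol (hydroxyl cis to the methyl group)
Conditions: (R)-1-methyl-3,3-diphenyltetrahydro-1H,3H-pyrrolo[1,2-c][1,3,2]oxazaborole (15 mol%), catecholborane, toluene, −78 °C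
Reagents that add atoms: none
Why: Corey–Bakshi–Shibata reduction, in which the alkene arm acts as the large group, so the (R)-catalyst gives the (S)-carbinol under reagent control; the remote C10 centre does not interfere and any minor enantiomer of 6 becomes a separable diastereomer.

Step 6
Reactants: 7 (1S,4R)-4-methyl-4-vinylcyclohex-2-en-1-ol
Product: 9 N,N-dimethyl-2-[(1S,6R)-6-methyl-6-vinylcyclohex-2-en-1-yl]acetamide, via ketene N,O-acetal 8 (not isolated)
Conditions: MeC(OMe)2NMe2, xylene, 140 °C
Reagents that add atoms: N,N-dimethylacetamide dimethyl acetal, COC(C)(OC)N(C)C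
Why: Eschenmoser–Claisen rearrangement; the suprafacial [3,3] shift of 8 transfers the C7–O configuration to C5, so the new C5–C4 bond lies cis to the C10 methyl group.

Step 7
Reactants: 9 N,N-dimethyl-2-[(1S,6R)-6-methyl-6-vinylcyclohex-2-en-1-yl]acetamide
Product: 11 (3aR,4R,7R,7aR)-7-iodo-4-methyl-4-vinylhexahydro-1-benzofuran-2(3H)-one, via iminium lactone 10 (not isolated)
Conditions: I2, THF/H2O (1:1), rt
Reagents that add atoms: iodine, II; water, O
Why: Iodolactonization of a γ,δ-unsaturated amide; the amide oxygen closes 5-exo onto C6 from the side-chain face while iodine adds anti at C7, and hydrolysis of 10 gives the cis-fused lactone, which sets C6–O cis to C4.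

Step 8
Reactants: 11 (3aR,4R,7R,7aR)-7-iodo-4-methyl-4-vinylhexahydro-1-benzofuran-2(3H)-one
Product: 12 (3aR,4R,7aS)-4-methyl-4-vinyl-3a,4,5,7a-tetrahydro-1-benzofuran-2(3H)-one
Conditions: DBU, toluene, 110 °C
Reagents that add atoms: none
Why: E2 dehydroiodination; only a C8 hydrogen can be anti-periplanar to the C7 iodide (the C6 hydrogen is syn), so the alkene forms at C7=C8.

Step 9
Reactants: 12 (3aR,4R,7aS)-4-methyl-4-vinyl-3a,4,5,7a-tetrahydro-1-benzofuran-2(3H)-one
Product: 15 (3aS,4R,7aS)-4-methyl-3-methylidene-4-vinyl-3a,4,5,7a-tetrahydro-1-benzofuran-2(3H)-one, via Mannich base 13 (not isolated), via ammonium iodide 14 (not isolated)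
Conditions: LiN(i-Pr)2, THF, −78 °C; CH2=NMe2+ I−, −78 °C to rt; MeI, MeOH, rt; aq. NaHCO3, CH2Cl2
Reagents that add atoms: Eschenmoser's salt, C=[N+](C)C.[I-]
Why: α-Methylenation of the lactone by Mannich reaction of its lithium enolate, N-methylation and β-elimination of trimethylamine; the mild final base avoids isomerization to the endocyclic butenolide and installs C3.

Step 10
Reactants: 15 (3aS,4R,7aS)-4-methyl-3-methylidene-4-vinyl-3a,4,5,7a-tetrahydro-1-benzofuran-2(3H)-one
Product: 16 (1S,5R,6S)-6-(3-hydroxyprop-1-en-2-yl)-5-methyl-5-vinylcyclohex-2-en-1-ol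
Conditions: i-Bu2AlH (4 equiv), CH2Cl2, −78 to 0 °C; Rochelle salt
Reagents that add atoms: none
Why: 1,2-Reduction of the α-methylene lactone through the lactol to the 2-methylene-1,4-diol with excess i-Bu2AlH; no stereocentre is touched.

Step 11
Reactants: 16 (1S,5R,6S)-6-(3-hydroxyprop-1-en-2-yl)-5-methyl-5-vinylcyclohex-2-en-1-ol
Product: 17 15-O-tert-butyldiphenylsilyl ether of 16 (C6 hydroxyl free)
Conditions: t-BuPh2SiCl (1.05 equiv), imidazole, CH2Cl2, 0 °C
Reagents that add atoms: tert-butyldiphenylsilyl chloride, CC(C)(C)[Si](Cl)(c1ccccc1)c1ccccc1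
Why: Selective silylation of the primary allylic hydroxyl over the hindered secondary one with a bulky silyl chloride.

Step 12
Reactants: 17 15-O-tert-butyldiphenylsilyl ether of 16
Product: 18 7,8-epoxy alcohol (epoxide syn to the C6 hydroxyl)
Conditions: VO(acac)2 (5 mol%), t-BuOOH, CH2Cl2, 0 °C to rt
Reagents that add atoms: tert-butyl hydroperoxide, CC(C)(C)OO
Why: Vanadium-catalysed hydroxyl-directed epoxidation (Sharpless–Michaelson); only the ring alkene allylic to the free C6 hydroxyl is oxidized, syn to it, while the vinyl and the merely homoallylic methylene groups are left alone.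

Step 13
Reactants: 18 7,8-epoxy alcohol
Product: 19 6-O-tert-butyldimethylsilyl ether of 18
Conditions: t-BuMe2SiOTf, 2,6-lutidine, CH2Cl2, −78 to 0 °C
Reagents that add atoms: tert-butyldimethylsilyl triflate, CC(C)(C)[Si](C)(C)OS(=O)(=O)C(F)(F)F
Why: Silylation of a hindered secondary alcohol with a silyl triflate under non-nucleophilic base; the epoxide survives.

Step 14
Reactants: 19 6-O-tert-butyldimethylsilyl ether of 18
Product: 20 C7,C8-dialdehyde (acyclic; C5, C6 and C10 defined)
Conditions: H5IO6 (2 equiv), Et2O–THF, 0 °C to rt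
Reagents that add atoms: orthoperiodic acid, OI(=O)(O)(O)(O)O
Why: Periodic acid opens the epoxide to the trans-diol and cleaves it in the same flask (glycol cleavage), a ring opening that does not touch the three C=C bonds; C6 keeps its configuration.

Step 15
Reactants: 20 C7,C8-dialdehyde
Product: 21 C8 dimethyl acetal with free C7 aldehyde
Conditions: HC(OMe)3, MeOH, PPTS (cat.), 0 °C
Reagents that add atoms: trimethyl orthoformate, COC(OC)OC; methanol, CO
Why: Kinetic chemoselective acetalization; the oxocarbenium ion at the unbranched C8 aldehyde forms readily, whereas the α-silyloxy, α-branched C7 aldehyde is inductively deactivated and hindered.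

Step 16
Reactants: 21 C8 dimethyl acetal with free C7 aldehyde; 22 methyl acrylate
Product: 23 Baylis–Hillman adduct (C7 carbinol, both epimers; C11=C13 methylene; C12 methyl ester)
Conditions: methyl acrylate (neat, excess), DABCO (1 equiv), MeOH (2 equiv), rt
Reagents that add atoms: none
Why: Morita–Baylis–Hillman reaction of an inductively activated α-oxy aldehyde; the new C7 carbinol centre is not controlled and need not be, since it becomes sp2 in the next step.

Step 17
Reactants: 23 Baylis–Hillman adduct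
Product: 24 (Z)-2-(bromomethyl)enoate with C8 dimethyl acetal
Conditions: NBS, Me2S, CH2Cl2, −20 to 0 °C
Reagents that add atoms: N-bromosuccinimide, O=C1CCC(=O)N1Br
Why: Corey–Kim-type activation of the allylic alcohol followed by bromide attack with allylic transposition gives the 2-(bromomethyl)enoate, Z by thermodynamic preference (C6 trans to the ester).

Step 18
Reactants: 24 (Z)-2-(bromomethyl)enoate with C8 dimethyl acetal
Product: 25 methyl (Z)-2-(bromomethyl)enoate C8 aldehyde (6-OTBS, 15-OTBDPS; key-step precursor)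
Conditions: 10% aq. oxalic acid on SiO2, CH2Cl2, rt
Reagents that add atoms: water, O
Why: Mild acetal hydrolysis on wet acidic silica frees the unactivated C8 aldehyde without touching the silyl ethers or the allylic bromide.

Step 19
Reactants: 25 methyl (Z)-2-(bromomethyl)enoate C8 aldehyde
Product: 27 cis-fused 8,12-α-methylene-γ-butyrolactone on ring C5–C10 (6-OTBS, 15-OTBDPS), via hydroxy ester 26 (not isolated)
Conditions: In powder (zerovalent indium, 2 equiv), THF/H2O (4:1), 0.01 M, rt; then PPTS (cat.), CH2Cl2, rt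
Reagents that add atoms: none
Why: Zerovalent indium inserts into the allylic C–Br bond of 25 and the resulting 2-(methoxycarbonyl)allylindium adds through its γ-carbon C7 to the C8 aldehyde in a six-membered cyclic transition state, an intramolecular Barbier (Nozaki–Hiyama-type) allylation of a 2-(bromomethyl)alk-2-enoate, which is a known route to cis-fused α-methylene-γ-butyrolactones. The carbocycle C5–C10 closes by 6-exo-trig attack on the carbonyl, the C11=C13 methylene appearing in the same event, and the C8 alkoxide of 26 then closes the lactone by 5-exo-trig acyl substitution on the methyl ester. C7 and C8 are set together: the Z-configured allyl unit reacts through a chair-like array that places C11 and O8 cis, and only a cis pair can lactonize. The face of C7 is set by the C6 silyloxy centre, since the isomer with C11 trans to O6 avoids the 1,3-diaxial crowding (C14 methyl, O6 and O8, or C4 and C11) that the all-cis alternative would suffer in the forming chair. The step needs chemoselectivity for the allylic bromide over the aldehyde, the silyl ethers and the other alkenes, which indium in aqueous THF provides, and high dilution suppresses intermolecular allylation.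

Step 20
Reactants: 27 cis-fused 8,12-α-methylene-γ-butyrolactone
Product: 29 8-hydroxy 12-(4-methoxybenzyl) ester, via potassium carboxylate 28 (not isolated)
Conditions: KOH (1.05 equiv), THF/H2O, 0 °C to rt; evaporate; 4-MeOC6H4CH2Cl, n-Bu4NI (cat.), DMF, 0 °C to rt
Reagents that add atoms: potassium hydroxide, [K+].[OH-]; 4-methoxybenzyl chloride, COc1ccc(CCl)cc1
Why: Saponification of the lactone and O-alkylation of the carboxylate without acidification; the salt cannot relactonize and the unactivated benzyl-type ester is a poor acyl donor towards the C8 hydroxyl.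

Step 21
Reactants: 30 3-methylfuran-2(5H)-one
Product: 33 4-methoxybenzyl (Z)-4-acetoxy-2-methylbut-2-enoate, via potassium hydroxy carboxylate 31 (not isolated), via hydroxy ester 32 (not isolated)
Conditions: KOH (1.0 equiv), H2O, rt; evaporate; 4-MeOC6H4CH2Cl, DMF, rt; then Ac2O, pyridine, DMAP (cat.), 0 °C
Reagents that add atoms: potassium hydroxide, [K+].[OH-]; 4-methoxybenzyl chloride, COc1ccc(CCl)cc1; acetic anhydride, CC(=O)OC(C)=O
Why: Hydroxide opening of the butenolide keeps the Z geometry that the ring imposes; carboxylate alkylation and immediate O-acetylation trap the open form before it can close again.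

Step 22
Reactants: 33 4-methoxybenzyl (Z)-4-acetoxy-2-methylbut-2-enoate
Product: 34 (Z)-4-acetoxy-2-methylbut-2-enoic acid
Conditions: TFA, anisole, CH2Cl2, 0 °C
Reagents that add atoms: none
Why: Acidolysis of the 4-methoxybenzyl ester with anisole as cation trap; no hydrolytic step is used, so the acetate and the Z alkene survive.

Step 23
Reactants: 29 8-hydroxy 12-(4-methoxybenzyl) ester; 34 (Z)-4-acetoxy-2-methylbut-2-enoic acid
Product: 36 8-O-[(Z)-4-acetoxy-2-methylbut-2-enoyl] 12-(4-methoxybenzyl) ester, via mixed anhydride 35 (not isolated)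
Conditions: 2,4,6-Cl3C6H2COCl, Et3N, toluene, rt; then 29, toluene, 80 °C (no DMAP)
Reagents that add atoms: none
Why: Yamaguchi esterification through the mixed anhydride; leaving out the nucleophilic catalyst avoids the addition–elimination pathway that isomerizes angelate-type acyl groups to the E isomer.

Step 24
Reactants: 36 8-O-acyl 12-(4-methoxybenzyl) ester
Product: 37 8-O-acyl 12-oic acid (6-OTBS, 15-OTBDPS)
Conditions: TFA (10% v/v), anisole, CH2Cl2, 0 °C, short reaction time
Reagents that add atoms: none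
Why: Acidolysis of the 4-methoxybenzyl ester; the secondary TBS and primary TBDPS ethers, the allylic acetate and the enoate esters tolerate brief cold TFA, and O6 stays blocked so the acid cannot close onto it.

Step 25
Reactants: 37 8-O-acyl 12-oic acid (6-OTBS, 15-OTBDPS)
Product: 38 target acid CNP0261293.1
Conditions: HF·pyridine, pyridine, THF, 0 °C to rt
Reagents that add atoms: none
Why: Fluoride-driven cleavage of both silyl ethers under pyridine-buffered conditions that leave the acetate, the Z-enoate ester and the α-methylene acid intact.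

**Compound list**
1 | methyl vinyl ketone | CC(=O)C=C | starting material
2 | 2-(triisopropylsilyloxy)buta-1,3-diene | C=CC(=C)O[Si](C(C)C)(C(C)C)C(C)C | intermediate
3 | methacrolein | CC(=C)C=O | starting material
4 | (S)-1-methyl-4-(triisopropylsilyloxy)cyclohex-3-ene-1-carbaldehyde | O=C[C@@]1(C)CCC(O[Si](C(C)C)(C(C)C)C(C)C)=CC1 | intermediate
5 | triisopropyl{[(4S)-4-methyl-4-vinylcyclohex-1-en-1-yl]oxy}silane | C=C[C@@]1(C)CCC(O[Si](C(C)C)(C(C)C)C(C)C)=CC1 | intermediate
6 | (R)-4-methyl-4-vinylcyclohex-2-en-1-one | C=C[C@@]1(C)CCC(=O)C=C1 | intermediate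
7 | (1S,4R)-4-methyl-4-vinylcyclohex-2-en-1-ol | C=C[C@@]1(C)CC[C@H](O)C=C1 | intermediate
8 | ketene N,O-acetal of 7 | C=C[C@@]1(C)CC[C@H](OC(=C)N(C)C)C=C1 | intermediate
9 | N,N-dimethyl-2-[(1S,6R)-6-methyl-6-vinylcyclohex-2-en-1-yl]acetamide | C=C[C@@]1(C)CCC=C[C@@H]1CC(=O)N(C)C | intermediate
10 | iminium lactone iodide | C=C[C@@]1(C)CC[C@@H](I)[C@@H]2OC(=[N+](C)C)C[C@H]12.[I-] | intermediate
11 | (3aR,4R,7R,7aR)-7-iodo-4-methyl-4-vinylhexahydro-1-benzofuran-2(3H)-one | C=C[C@@]1(C)CC[C@@H](I)[C@@H]2OC(=O)C[C@H]12 | intermediate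
12 | (3aR,4R,7aS)-4-methyl-4-vinyl-3a,4,5,7a-tetrahydro-1-benzofuran-2(3H)-one | C=C[C@@]1(C)CC=C[C@@H]2OC(=O)C[C@H]12 | intermediate
13 | 3-(dimethylaminomethyl) lactone (Mannich base, C3 epimers) | C=C[C@@]1(C)CC=C[C@@H]2OC(=O)C(CN(C)C)[C@H]12 | intermediate
14 | trimethylammonium iodide of 13 | C=C[C@@]1(C)CC=C[C@@H]2OC(=O)C(C[N+](C)(C)C)[C@H]12.[I-] | intermediate
15 | (3aS,4R,7aS)-4-methyl-3-methylidene-4-vinyl-3a,4,5,7a-tetrahydro-1-benzofuran-2(3H)-one | C=C[C@@]1(C)CC=C[C@@H]2OC(=O)C(=C)[C@H]12 | intermediate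
16 | (1S,5R,6S)-6-(3-hydroxyprop-1-en-2-yl)-5-methyl-5-vinylcyclohex-2-en-1-ol | C=C[C@@]1(C)CC=C[C@H](O)[C@@H]1C(=C)CO | intermediate
17 | 15-O-TBDPS ether of 16 | C=C[C@@]1(C)CC=C[C@H](O)[C@@H]1C(=C)CO[Si](c1ccccc1)(c1ccccc1)C(C)(C)C | intermediate
18 | 7,8-epoxy alcohol (epoxide syn to 6-OH) | C=C[C@@]1(C)C[C@@H]2O[C@@H]2[C@H](O)[C@@H]1C(=C)CO[Si](c1ccccc1)(c1ccccc1)C(C)(C)C | intermediate
19 | 6-O-TBS ether of 18 | C=C[C@@]1(C)C[C@@H]2O[C@@H]2[C@H](O[Si](C)(C)C(C)(C)C)[C@@H]1C(=C)CO[Si](c1ccccc1)(c1ccccc1)C(C)(C)C | intermediate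
20 | C7,C8-dialdehyde | O=CC[C@](C)(C=C)[C@@H](C(=C)CO[Si](c1ccccc1)(c1ccccc1)C(C)(C)C)[C@@H](O[Si](C)(C)C(C)(C)C)C=O | intermediate
21 | C8 dimethyl acetal, C7 aldehyde | COC(OC)C[C@](C)(C=C)[C@@H](C(=C)CO[Si](c1ccccc1)(c1ccccc1)C(C)(C)C)[C@@H](O[Si](C)(C)C(C)(C)C)C=O | intermediate
22 | methyl acrylate | C=CC(=O)OC | starting material
23 | Baylis–Hillman adduct (C7 epimers) | COC(OC)C[C@](C)(C=C)[C@@H](C(=C)CO[Si](c1ccccc1)(c1ccccc1)C(C)(C)C)[C@@H](O[Si](C)(C)C(C)(C)C)C(O)C(=C)C(=O)OC | intermediate
24 | (Z)-2-(bromomethyl)enoate, C8 dimethyl acetal | COC(OC)C[C@](C)(C=C)[C@@H](C(=C)CO[Si](c1ccccc1)(c1ccccc1)C(C)(C)C)[C@@H](O[Si](C)(C)C(C)(C)C)/C=C(\CBr)C(=O)OC | intermediate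
25 | (Z)-2-(bromomethyl)enoate C8 aldehyde (key-step precursor) | O=CC[C@](C)(C=C)[C@@H](C(=C)CO[Si](c1ccccc1)(c1ccccc1)C(C)(C)C)[C@@H](O[Si](C)(C)C(C)(C)C)/C=C(\CBr)C(=O)OC | intermediate
26 | 8-hydroxy methyl ester | C=C[C@@]1(C)C[C@@H](O)[C@@H](C(=C)C(=O)OC)[C@H](O[Si](C)(C)C(C)(C)C)[C@@H]1C(=C)CO[Si](c1ccccc1)(c1ccccc1)C(C)(C)C | intermediate
27 | cis-fused 8,12-α-methylene lactone (key-step product) | C=C[C@@]1(C)C[C@H]2OC(=O)C(=C)[C@H]2[C@H](O[Si](C)(C)C(C)(C)C)[C@@H]1C(=C)CO[Si](c1ccccc1)(c1ccccc1)C(C)(C)C | intermediate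
28 | potassium 8-hydroxy carboxylate | C=C[C@@]1(C)C[C@@H](O)[C@@H](C(=C)C(=O)[O-])[C@H](O[Si](C)(C)C(C)(C)C)[C@@H]1C(=C)CO[Si](c1ccccc1)(c1ccccc1)C(C)(C)C.[K+] | intermediate
29 | 8-hydroxy 12-(4-methoxybenzyl) ester | C=C[C@@]1(C)C[C@@H](O)[C@@H](C(=C)C(=O)OCc2ccc(OC)cc2)[C@H](O[Si](C)(C)C(C)(C)C)[C@@H]1C(=C)CO[Si](c1ccccc1)(c1ccccc1)C(C)(C)C | intermediate
30 | 3-methylfuran-2(5H)-one | CC1=CCOC1=O | starting material
31 | potassium (Z)-4-hydroxy-2-methylbut-2-enoate | O=C([O-])/C(C)=C\CO.[K+] | intermediate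
32 | 4-methoxybenzyl (Z)-4-hydroxy-2-methylbut-2-enoate | COc1ccc(COC(=O)/C(C)=C\CO)cc1 | intermediate
33 | 4-methoxybenzyl (Z)-4-acetoxy-2-methylbut-2-enoate | COc1ccc(COC(=O)/C(C)=C\COC(C)=O)cc1 | intermediate
34 | (Z)-4-acetoxy-2-methylbut-2-enoic acid | O=C(O)/C(C)=C\COC(C)=O | intermediate
35 | mixed anhydride of 34 with 2,4,6-trichlorobenzoic acid | O=C(OC(=O)c1c(Cl)cc(Cl)cc1Cl)/C(C)=C\COC(C)=O | intermediate
36 | 8-O-acyl 12-(4-methoxybenzyl) ester | C=C[C@@]1(C)C[C@@H](OC(=O)/C(C)=C\COC(C)=O)[C@@H](C(=C)C(=O)OCc2ccc(OC)cc2)[C@H](O[Si](C)(C)C(C)(C)C)[C@@H]1C(=C)CO[Si](c1ccccc1)(c1ccccc1)C(C)(C)C | intermediate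
37 | 8-O-acyl 12-oic acid, 6-OTBS, 15-OTBDPS | C=C[C@@]1(C)C[C@@H](OC(=O)/C(C)=C\COC(C)=O)[C@@H](C(=C)C(=O)O)[C@H](O[Si](C)(C)C(C)(C)C)[C@@H]1C(=C)CO[Si](c1ccccc1)(c1ccccc1)C(C)(C)C | intermediate
38 | CNP0261293.1 | C=C[C@@]1(C)C[C@@H](OC(=O)/C(C)=C\COC(C)=O)[C@@H](C(=C)C(=O)O)[C@H](O)[C@@H]1C(=C)CO | target

**Step count**
Total: 25 steps. Longest linear sequence: 23 steps (steps 1–20 and 23–25); steps 21–22 are the side-chain branch.

**Steps most likely to fail**

Step 19. The ring closure may show poor facial discrimination at C7/C8, or the allylindium may be protonated or couple intermolecularly before it cyclizes. The fallback generates the allyl nucleophile catalytically from an allylic acetate instead of a bromide. It sets out from alcohol 23: acetylation (Ac2O, pyridine, DMAP) gives the allylic acetate acetal F1, and wet silica/oxalic acid unmasks the aldehyde to give the acetate aldehyde F2. Pd(PPh3)4 (zerovalent palladium, 5 mol%) with InI (monovalent indium iodide) in THF turns the acetate into a π-allylpalladium species that is transmetalated to an allylindium held at low stationary concentration (umpolung allylation). Et2Zn in place of InI gives an allylzinc with a tighter transition state if the selectivity needs to change. Addition through C7 to the C8 aldehyde and lactonization of hydroxy ester 26 bring the route back at lactone 27.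

Step 16. Amine-catalysed addition may be too slow on this hindered aldehyde, and prolonged exposure to DABCO may epimerize C6 or let the aldehyde degrade. The fallback replaces amine catalysis by a preformed α-metalated acrylate. It sets out from aldehyde 21: [α-(methoxycarbonyl)vinyl]diisobutylalane, made from methyl propiolate and i-Bu2AlH with N-methylmorpholine N-oxide in THF at 0 °C, is added to 21 at −78 °C. Its 1,2-addition gives the same adduct, so the route is rejoined at 23 with no new intermediate.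

Step 23. The free C8 hydroxyl may close back onto the cis C12 ester (relactonization to 27) faster than it is acylated under the heated conditions. The fallback removes the ester during acylation. It sets out from lactone 27: i-Bu2AlH reduces it to the C8,C12-diol F3, and Et3SiCl/imidazole at −20 °C silylates only the primary allylic hydroxyl to give the 12-O-triethylsilyl ether F4. Yamaguchi acylation with 34 then gives the 8-O-acyl silyl ether F5, which has no ester to lactonize onto. PPTS in MeOH at 0 °C removes the triethylsilyl group to give the allylic alcohol F6, MnO2 in CH2Cl2 oxidizes it to the enal F7, and NaClO2/NaH2PO4/2-methyl-2-butene in t-BuOH–H2O gives the acid, rejoining the route at 37.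

**Further compounds**
F1 | step 19 | Baylis–Hillman acetate, C8 dimethyl acetal | COC(OC)C[C@](C)(C=C)[C@@H](C(=C)CO[Si](c1ccccc1)(c1ccccc1)C(C)(C)C)[C@@H](O[Si](C)(C)C(C)(C)C)C(OC(C)=O)C(=C)C(=O)OC
F2 | step 19 | Baylis–Hillman acetate, C8 aldehyde | O=CC[C@](C)(C=C)[C@@H](C(=C)CO[Si](c1ccccc1)(c1ccccc1)C(C)(C)C)[C@@H](O[Si](C)(C)C(C)(C)C)C(OC(C)=O)C(=C)C(=O)OC
F0 | step 16 | none | none
F3 | step 23 | C8,C12-diol | C=C[C@@]1(C)C[C@@H](O)[C@@H](C(=C)CO)[C@H](O[Si](C)(C)C(C)(C)C)[C@@H]1C(=C)CO[Si](c1ccccc1)(c1ccccc1)C(C)(C)C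
F4 | step 23 | 12-O-triethylsilyl ether of the diol | C=C[C@@]1(C)C[C@@H](O)[C@@H](C(=C)CO[Si](CC)(CC)CC)[C@H](O[Si](C)(C)C(C)(C)C)[C@@H]1C(=C)CO[Si](c1ccccc1)(c1ccccc1)C(C)(C)C
F5 | step 23 | 8-O-acyl 12-O-triethylsilyl ether | C=C[C@@]1(C)C[C@@H](OC(=O)/C(C)=C\COC(C)=O)[C@@H](C(=C)CO[Si](CC)(CC)CC)[C@H](O[Si](C)(C)C(C)(C)C)[C@@H]1C(=C)CO[Si](c1ccccc1)(c1ccccc1)C(C)(C)C
F6 | step 23 | 8-O-acyl C12 allylic alcohol | C=C[C@@]1(C)C[C@@H](OC(=O)/C(C)=C\COC(C)=O)[C@@H](C(=C)CO)[C@H](O[Si](C)(C)C(C)(C)C)[C@@H]1C(=C)CO[Si](c1ccccc1)(c1ccccc1)C(C)(C)C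
F7 | step 23 | 8-O-acyl C12 enal | C=C[C@@]1(C)C[C@@H](OC(=O)/C(C)=C\COC(C)=O)[C@@H](C(=C)C=O)[C@H](O[Si](C)(C)C(C)(C)C)[C@@H]1C(=C)CO[Si](c1ccccc1)(c1ccccc1)C(C)(C)C
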